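**Plan**

- Retrosynthesis: the two galloyl esters at O3 and O5 come off first. Ring C is then opened at both bonds that hold ring A, O1–C8a and C4–C4a. Last, C2–C3 is cut as an aldol bond.
- Enabling feature: ring A is attached through two neighbouring carbons, C8a (bound to O1) and C4a (bound to C4), and C4a has the oxygen-bearing C5 as its other neighbour. This is what a 3-alkoxy aryne delivers when an oxygen nucleophile enters at the far aryne carbon and a carbon electrophile at the near one.
- Forward order: ring B and the C2–C3–C4 chain are built first (glycolate aldol, reduction, bromination). Ring A is made separately from phloroglucinol as an ortho-silyl aryl triflate with O5 as MOM ether and O7 as benzyl ether. Ring C closes when the aryne joins ring A to the chain; MOM removal, double galloylation and hydrogenolysis finish.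
- Stereochemistry: C2 (R) and C3 (R), cis, both arise in one auxiliary-controlled syn glycolate aldol reaction with (S)-4-benzyl-oxazolidinone. No later step breaks a bond at either centre.

Key step: step 13

Remark: flavan numbering (O1, C2, C3, C4, C4a, C5 to C8, C8a) and ring letters (A phloroglucinol-derived, B pyrogallol-derived, C pyran) are used throughout; the hydroxyl of the bromo alcohol is masked as a trimethylsilyl ether so that the key step runs without any proton donor.

**Route**

Step 1
Reactants: 1 phloroglucinol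
Product: 2 5-(benzyloxy)benzene-1,3-diol
Conditions: BnBr (0.4 equiv), K2CO3, DMF, 0 °C → rt
Reagents that add atoms: benzyl bromide, BrCc1ccccc1
Why: Williamson etherification under statistical control, in which the cheap triol is used in large excess so that the mono-ether should dominate, O-alkylation is favoured in DMF, and unreacted 1 is washed out with water.

Step 2
Reactants: 2 5-(benzyloxy)benzene-1,3-diol
Product: 3 3-(benzyloxy)-5-(methoxymethoxy)phenol
Conditions: MOMCl (1.0 equiv), i-Pr2NEt, THF, 0 °C → rt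
Reagents that add atoms: chloromethyl methyl ether, COCCl
Why: Williamson-type O-alkylation of a symmetric diol with one equivalent of MOMCl should give a single mono-acetal beside separable, recyclable diol and bis-acetal, after which the three oxygens of ring A are all different.

Step 3
Reactants: 3 3-(benzyloxy)-5-(methoxymethoxy)phenol
Product: 4 3-(benzyloxy)-5-(methoxymethoxy)phenyl isopropylcarbamate
Conditions: i-PrNCO, Et3N (cat.), CH2Cl2, rt
Reagents that add atoms: isopropyl isocyanate, CC(C)N=C=O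
Why: Base-catalysed addition of the phenol to the isocyanate (carbamoylation) installs an N-isopropyl carbamate that is a strong ortho-director and can later be removed under mild base.

Step 4
Reactants: 4 3-(benzyloxy)-5-(methoxymethoxy)phenyl isopropylcarbamate
Product: 8 5-(benzyloxy)-3-(methoxymethoxy)-2-(trimethylsilyl)phenyl isopropylcarbamate, via N-silyl carbamate 5 (not isolated), via aryllithium 6 (not isolated), via N-silyl C-silyl carbamate 7 (not isolated)
Conditions: TBSOTf, TMEDA, Et2O, 0 °C → rt; n-BuLi, TMEDA, −78 °C; TMSCl, −78 °C → rt; aq. NH4Cl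
Reagents that add atoms: chlorotrimethylsilane, C[Si](C)(C)Cl
Why: Directed ortho-metalation, in which after N-silylation in the flask the O-carbamate and the OMOM group (the two strongest directors on the ring) act together on the one carbon between them, so lithiation and C-silylation should occur there and not next to the weakly directing benzyloxy group, and the N–Si bond is hydrolysed on work-up.

Step 5
Reactants: 8 5-(benzyloxy)-3-(methoxymethoxy)-2-(trimethylsilyl)phenyl isopropylcarbamate
Product: 10 5-(benzyloxy)-3-(methoxymethoxy)-2-(trimethylsilyl)phenyl trifluoromethanesulfonate, via silyl phenoxide 9 (not isolated)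
Conditions: DBU, Et2NH, MeCN, 40 °C; then PhNTf2, rt
Reagents that add atoms: N-phenylbis(trifluoromethanesulfonimide), O=S(=O)(N(c1ccccc1)S(=O)(=O)C(F)(F)F)C(F)(F)F
Why: E1cB carbamate cleavage (DBU removes the N–H proton, the phenoxide leaves and Et2NH captures the isocyanate) followed by O-sulfonylation of the phenoxide in the same flask is the standard entry to ortho-silyl aryl triflates and avoids acid that would attack the C–Si bond or the acetal.

Step 6
Reactants: 11 methyl glycolate
Product: 12 methyl 2-(methoxymethoxy)acetate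
Conditions: MOMCl, i-Pr2NEt, CH2Cl2, 0 °C → rt
Reagents that add atoms: chloromethyl methyl ether, COCCl
Why: O-alkylation of the primary alcohol with MOMCl and a hindered amine base (acetal protection) leaves the ester untouched.

Step 7
Reactants: 12 methyl 2-(methoxymethoxy)acetate
Product: 13 2-(methoxymethoxy)acetic acid
Conditions: LiOH, THF/H2O, 0 °C → rt; then 1 M HCl to pH 3, 0 °C
Reagents that add atoms: lithium hydroxide, [Li+].[OH-]
Why: Ester saponification, in which the MOM acetal is stable to base and should survive the brief, cold acidification.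

Step 8
Reactants: 13 2-(methoxymethoxy)acetic acid; 14 (S)-4-benzyl-1,3-oxazolidin-2-one
Product: 16 (S)-4-benzyl-3-[2-(methoxymethoxy)acetyl]-1,3-oxazolidin-2-one, via mixed pivalic anhydride 15 (not isolated)
Conditions: PivCl, Et3N, THF, −20 °C; then LiCl, 14, −20 °C → rt
Reagents that add atoms: none
Why: N-acylation of the oxazolidinone through the mixed pivalic anhydride with LiCl/Et3N activation, where the hindered pivaloyl carbonyl is not attacked.

Step 9
Reactants: 16 (S)-4-benzyl-3-[2-(methoxymethoxy)acetyl]-1,3-oxazolidin-2-one; 17 3,4,5-tris(benzyloxy)benzaldehyde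
Product: 19 (S)-4-benzyl-3-[(2S,3R)-3-hydroxy-2-(methoxymethoxy)-3-[3,4,5-tris(benzyloxy)phenyl]propanoyl]-1,3-oxazolidin-2-one, via boron enolate 18 (not isolated)
Conditions: Et3N, n-Bu2BOTf, CH2Cl2, −78 → 0 °C; 17, −78 → 0 °C; then pH 7 buffer, MeOH, H2O2, 0 °C
Reagents that add atoms: none
Why: Evans boron-mediated syn glycolate aldol reaction, in which the (Z)-enolate reacts through a chair Zimmerman–Traxler transition state on the face opposite the benzyl group of the (S)-auxiliary and thereby sets both stereocentres as (2S,3R), syn (the future C3 and C2 of the chromane).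

Step 10
Reactants: 19 (S)-4-benzyl-3-[(2S,3R)-3-hydroxy-2-(methoxymethoxy)-3-[3,4,5-tris(benzyloxy)phenyl]propanoyl]-1,3-oxazolidin-2-one
Product: 20 (1R,2R)-2-(methoxymethoxy)-1-[3,4,5-tris(benzyloxy)phenyl]propane-1,3-diol
Conditions: LiBH4, MeOH (1 equiv), THF, 0 °C
Reagents that add atoms: none
Why: Reductive cleavage of the N-acyl oxazolidinone by LiBH4 (attack at the exocyclic carbonyl, auxiliary recovered) should give the primary alcohol without touching either stereocentre.

Step 11
Reactants: 20 (1R,2R)-2-(methoxymethoxy)-1-[3,4,5-tris(benzyloxy)phenyl]propane-1,3-diol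
Product: 21 (1R,2S)-3-bromo-2-(methoxymethoxy)-1-[3,4,5-tris(benzyloxy)phenyl]propan-1-ol
Conditions: CBr4, PPh3, 2,6-lutidine, CH2Cl2, −20 → 0 °C
Reagents that add atoms: carbon tetrabromide, BrC(Br)(Br)Br
Why: Appel bromination, in which the unhindered primary hydroxyl forms the alkoxyphosphonium ion and is displaced by bromide much faster than the hindered secondary benzylic one, while lutidine keeps the medium neutral for the acetal.

Step 12
Reactants: 21 (1R,2S)-3-bromo-2-(methoxymethoxy)-1-[3,4,5-tris(benzyloxy)phenyl]propan-1-ol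
Product: 22 [(1R,2S)-3-bromo-2-(methoxymethoxy)-1-[3,4,5-tris(benzyloxy)phenyl]propoxy]trimethylsilane
Conditions: TMSCl, imidazole, CH2Cl2, 0 °C
Reagents that add atoms: chlorotrimethylsilane, C[Si](C)(C)Cl
Why: O-silylation of the secondary alcohol removes the only acidic proton and stores the alkoxide in a form that fluoride will release.

Step 13
Reactants: 22 [(1R,2S)-3-bromo-2-(methoxymethoxy)-1-[3,4,5-tris(benzyloxy)phenyl]propoxy]trimethylsilane; 10 5-(benzyloxy)-3-(methoxymethoxy)-2-(trimethylsilyl)phenyl trifluoromethanesulfonate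
Product: 26 (2R,3R)-7-(benzyloxy)-3,5-bis(methoxymethoxy)-2-[3,4,5-tris(benzyloxy)phenyl]chromane, via caesium alkoxide 23 (not isolated), via aryne 24 (not isolated), via aryl caesium adduct 25 (not isolated)
Conditions: CsF (4 equiv), 18-crown-6, THF, 0 °C → rt; 10 in excess (1.5 equiv), strictly anhydrous
Reagents that add atoms: none
Why: Proposed new method: fluoride cleaves the O–SiMe3 bond of 22 to the proton-free caesium alkoxide 23 and, by attack on the aryl silane of 10 with loss of triflate, releases aryne 24; 23 adds to the aryne carbon meta to the OMOM group (O1–C8a), which leaves the aryl anion 25 on the carbon flanked by the two oxygens, and this anion displaces the primary bromide in an intramolecular SN2 reaction (C4–C4a). The closest known reaction types are fluoride-triggered aryne annulations in which a heteroatom nucleophile adds and the aryl anion is caught by a tethered ester (xanthones from salicylates, acridones from anthranilates) and the Parham cycloalkylation of aryllithiums onto tethered alkyl bromides; an sp3 halide as the internal trap after alkoxide addition is the new element. Ring C closes in a 6-exo-tet mode. No stereocentre is created: C2 and C3 of the chromane come unchanged from 22, because bonds form only at oxygen and at the CH2 carbon. The step needs regioselective C–O bond formation, secured by the inductively withdrawing 3-alkoxy group that makes the distal aryne carbon the electrophilic one, and alkylation in preference to protonation of 25, secured by the silyl-masked hydroxyl, by THF in place of acetonitrile and by the six-membered transition state. Premature four-membered ring closure or fragmentation of 23 should be held back because 10, present in excess, re-silylates free alkoxide while generating more aryne.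

Step 14
Reactants: 26 (2R,3R)-7-(benzyloxy)-3,5-bis(methoxymethoxy)-2-[3,4,5-tris(benzyloxy)phenyl]chromane
Product: 27 (2R,3R)-7-(benzyloxy)-2-[3,4,5-tris(benzyloxy)phenyl]chromane-3,5-diol
Conditions: HCl (conc., cat.), MeOH/THF, 40 °C
Reagents that add atoms: none
Why: Acid-catalysed transacetalisation to methanol should remove the aryl and the alkyl MOM group in one operation while the benzyl ethers and the chromane ring stay intact.

Step 15
Reactants: 27 (2R,3R)-7-(benzyloxy)-2-[3,4,5-tris(benzyloxy)phenyl]chromane-3,5-diol; 28 3,4,5-tris(benzyloxy)benzoic acid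
Product: 29 (2R,3R)-7-(benzyloxy)-2-[3,4,5-tris(benzyloxy)phenyl]chromane-3,5-diyl bis[3,4,5-tris(benzyloxy)benzoate]
Conditions: 28 (3 equiv), EDC·HCl, DMAP, CH2Cl2, rt
Reagents that add atoms: none
Why: Steglich esterification (carbodiimide activation, DMAP acyl transfer) acylates the phenol O5 and the secondary alcohol O3, the only free hydroxyls, while O7 stays benzylated.

Step 16
Reactants: 29 (2R,3R)-7-(benzyloxy)-2-[3,4,5-tris(benzyloxy)phenyl]chromane-3,5-diyl bis[3,4,5-tris(benzyloxy)benzoate]
Product: 30 epigallocatechin 3,5-digallate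
Conditions: H2 (1 atm), Pd(OH)2/C, THF/MeOH, rt
Reagents that add atoms: none
Why: Catalytic hydrogenolysis of all ten benzyl ethers under neutral conditions, as established for benzylated flavan-3-ol gallates, should leave both esters and the two stereocentres untouched.

**Compound list**

1 | phloroglucinol (benzene-1,3,5-triol) | Oc1cc(O)cc(O)c1 | starting material
2 | 5-(benzyloxy)benzene-1,3-diol | Oc1cc(O)cc(OCc2ccccc2)c1 | intermediate
3 | 3-(benzyloxy)-5-(methoxymethoxy)phenol | COCOc1cc(O)cc(OCc2ccccc2)c1 | intermediate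
4 | 3-(benzyloxy)-5-(methoxymethoxy)phenyl isopropylcarbamate | CC(C)NC(=O)Oc1cc(OCOC)cc(OCc2ccccc2)c1 | intermediate
5 | 3-(benzyloxy)-5-(methoxymethoxy)phenyl N-(tert-butyldimethylsilyl)-N-isopropylcarbamate (not isolated) | CC(C)N(C(=O)Oc1cc(OCOC)cc(OCc2ccccc2)c1)[Si](C)(C)C(C)(C)C | intermediate
6 | [4-(benzyloxy)-2-{[N-(tert-butyldimethylsilyl)-N-isopropylcarbamoyl]oxy}-6-(methoxymethoxy)phenyl]lithium (not isolated) | [Li]c1c(OCOC)cc(OCc2ccccc2)cc1OC(=O)N(C(C)C)[Si](C)(C)C(C)(C)C | intermediate
7 | 5-(benzyloxy)-3-(methoxymethoxy)-2-(trimethylsilyl)phenyl N-(tert-butyldimethylsilyl)-N-isopropylcarbamate (not isolated) | C[Si](C)(C)c1c(OCOC)cc(OCc2ccccc2)cc1OC(=O)N(C(C)C)[Si](C)(C)C(C)(C)C | intermediate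
8 | 5-(benzyloxy)-3-(methoxymethoxy)-2-(trimethylsilyl)phenyl isopropylcarbamate | C[Si](C)(C)c1c(OCOC)cc(OCc2ccccc2)cc1OC(=O)NC(C)C | intermediate
9 | 5-(benzyloxy)-3-(methoxymethoxy)-2-(trimethylsilyl)phenol, present as its DBU-H phenoxide (not isolated) | C[Si](C)(C)c1c(OCOC)cc(OCc2ccccc2)cc1O | intermediate
10 | 5-(benzyloxy)-3-(methoxymethoxy)-2-(trimethylsilyl)phenyl trifluoromethanesulfonate | C[Si](C)(C)c1c(OCOC)cc(OCc2ccccc2)cc1OS(=O)(=O)C(F)(F)F | intermediate
11 | methyl glycolate (methyl 2-hydroxyacetate) | COC(=O)CO | starting material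
12 | methyl 2-(methoxymethoxy)acetate | COCOCC(=O)OC | intermediate
13 | 2-(methoxymethoxy)acetic acid | COCOCC(=O)O | intermediate
14 | (S)-4-benzyl-1,3-oxazolidin-2-one | O=C1N[C@@H](Cc2ccccc2)CO1 | starting material
15 | 2-(methoxymethoxy)acetic pivalic anhydride (not isolated) | COCOCC(=O)OC(=O)C(C)(C)C | intermediate
16 | (S)-4-benzyl-3-[2-(methoxymethoxy)acetyl]-1,3-oxazolidin-2-one | COCOCC(=O)N1C(=O)OC[C@@H]1Cc1ccccc1 | intermediate
17 | 3,4,5-tris(benzyloxy)benzaldehyde | O=Cc1cc(OCc2ccccc2)c(OCc2ccccc2)c(OCc2ccccc2)c1 | starting material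
18 | (Z)-dibutylboron enolate of 16 (not isolated) | CCCCB(CCCC)O/C(=C\OCOC)N1C(=O)OC[C@@H]1Cc1ccccc1 | intermediate
19 | (S)-4-benzyl-3-[(2S,3R)-3-hydroxy-2-(methoxymethoxy)-3-[3,4,5-tris(benzyloxy)phenyl]propanoyl]-1,3-oxazolidin-2-one | COCO[C@H](C(=O)N1C(=O)OC[C@@H]1Cc1ccccc1)[C@H](O)c1cc(OCc2ccccc2)c(OCc2ccccc2)c(OCc2ccccc2)c1 | intermediate
20 | (1R,2R)-2-(methoxymethoxy)-1-[3,4,5-tris(benzyloxy)phenyl]propane-1,3-diol | OC[C@@H](OCOC)[C@H](O)c1cc(OCc2ccccc2)c(OCc2ccccc2)c(OCc2ccccc2)c1 | intermediate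
21 | (1R,2S)-3-bromo-2-(methoxymethoxy)-1-[3,4,5-tris(benzyloxy)phenyl]propan-1-ol | BrC[C@@H](OCOC)[C@H](O)c1cc(OCc2ccccc2)c(OCc2ccccc2)c(OCc2ccccc2)c1 | intermediate
22 | [(1R,2S)-3-bromo-2-(methoxymethoxy)-1-[3,4,5-tris(benzyloxy)phenyl]propoxy]trimethylsilane | BrC[C@@H](OCOC)[C@H](O[Si](C)(C)C)c1cc(OCc2ccccc2)c(OCc2ccccc2)c(OCc2ccccc2)c1 | intermediate
23 | caesium (1R,2S)-3-bromo-2-(methoxymethoxy)-1-[3,4,5-tris(benzyloxy)phenyl]propan-1-olate (not isolated) | BrC[C@@H](OCOC)[C@H]([O-])c1cc(OCc2ccccc2)c(OCc2ccccc2)c(OCc2ccccc2)c1.[Cs+] | intermediate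
24 | 5-(benzyloxy)-3-(methoxymethoxy)benzyne (1,2-didehydroarene, not isolated) | COCOC1=CC(OCc2ccccc2)=CC#C1 | intermediate
25 | {4-(benzyloxy)-2-[(1R,2S)-3-bromo-2-(methoxymethoxy)-1-[3,4,5-tris(benzyloxy)phenyl]propoxy]-6-(methoxymethoxy)phenyl}caesium (not isolated) | BrC[C@@H](OCOC)[C@H](Oc1cc(OCc2ccccc2)cc(OCOC)c1[Cs])c1cc(OCc2ccccc2)c(OCc2ccccc2)c(OCc2ccccc2)c1 | intermediate
26 | (2R,3R)-7-(benzyloxy)-3,5-bis(methoxymethoxy)-2-[3,4,5-tris(benzyloxy)phenyl]chromane | COCO[C@@H]1Cc2c(OCOC)cc(OCc3ccccc3)cc2O[C@@H]1c1cc(OCc2ccccc2)c(OCc2ccccc2)c(OCc2ccccc2)c1 | intermediate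
27 | (2R,3R)-7-(benzyloxy)-2-[3,4,5-tris(benzyloxy)phenyl]chromane-3,5-diol | O[C@@H]1Cc2c(O)cc(OCc3ccccc3)cc2O[C@@H]1c1cc(OCc2ccccc2)c(OCc2ccccc2)c(OCc2ccccc2)c1 | intermediate
28 | 3,4,5-tris(benzyloxy)benzoic acid | O=C(O)c1cc(OCc2ccccc2)c(OCc2ccccc2)c(OCc2ccccc2)c1 | starting material
29 | (2R,3R)-7-(benzyloxy)-2-[3,4,5-tris(benzyloxy)phenyl]chromane-3,5-diyl bis[3,4,5-tris(benzyloxy)benzoate] | O=C(Oc1cc(OCc3ccccc3)cc2c1C[C@@H](OC(=O)c1cc(OCc3ccccc3)c(OCc3ccccc3)c(OCc3ccccc3)c1)[C@@H](c1cc(OCc3ccccc3)c(OCc3ccccc3)c(OCc3ccccc3)c1)O2)c1cc(OCc2ccccc2)c(OCc2ccccc2)c(OCc2ccccc2)c1 | intermediate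
30 | epigallocatechin 3,5-digallate, (2R,3R) | O=C(Oc1cc(O)cc2c1C[C@@H](OC(=O)c1cc(O)c(O)c(O)c1)[C@@H](c1cc(O)c(O)c(O)c1)O2)c1cc(O)c(O)c(O)c1 | target

**Step count**

Total: 16 steps. Longest linear sequence: 11 steps (steps 6 to 16, from methyl glycolate). The ring A branch (steps 1 to 5) joins at step 13.

**Steps most likely to fail**

1. Step 13 (aryne annulation). Several processes could compete with ring closure:
   - proton capture by the aryl anion, or a 1,4-proton shift from the benzylic C–H;
   - four-membered ring closure or fragmentation of the bromo alkoxide before it meets the aryne;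
   - halogen–metal exchange at the CH2Br group in place of substitution.

   Fallback by known chemistry: the same two bonds are made one after the other, by aryllithium alkylation and then intramolecular SNAr etherification. It sets out from aldol adduct 19. Silylation (TBSCl, imidazole, DMF) should give (S)-4-benzyl-3-[(2S,3R)-3-(tert-butyldimethylsilyloxy)-2-(methoxymethoxy)-3-[3,4,5-tris(benzyloxy)phenyl]propanoyl]-1,3-oxazolidin-2-one F1. LiBH4 reduction should give (2R,3R)-3-(tert-butyldimethylsilyloxy)-2-(methoxymethoxy)-3-[3,4,5-tris(benzyloxy)phenyl]propan-1-ol F2, and Tf2O with 2,6-lutidine in CH2Cl2 at −78 °C the corresponding primary triflate F3. The ring A partner comes from commercial 3,5-difluorophenol: MOM protection to 1,3-difluoro-5-(methoxymethoxy)benzene F4, then displacement of one fluoride with BnONa (NMP, 100 °C) to 1-(benzyloxy)-3-fluoro-5-(methoxymethoxy)benzene F5. F5 is lithiated between fluorine and the acetal oxygen (n-BuLi, THF, −78 °C) and alkylated in the same flask by F3, forming C4–C4a in tert-butyl{[(1R,2R)-3-[4-(benzyloxy)-2-fluoro-6-(methoxymethoxy)phenyl]-2-(methoxymethoxy)-1-[3,4,5-tris(benzyloxy)phenyl]propoxy}dimethylsilane F6. TBAF frees (1R,2R)-3-[4-(benzyloxy)-2-fluoro-6-(methoxymethoxy)phenyl]-2-(methoxymethoxy)-1-[3,4,5-tris(benzyloxy)phenyl]propan-1-ol F7. KH in THF/DMF then closes O1–C8a by displacement of fluoride with retention at C2, and the route is rejoined at chromane 26.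

2. Step 4 (ortho-silylation). Metalation could go to a ring carbon next to the benzyloxy group, or the silyl triflate could attack the MOM acetal before the carbamate nitrogen is capped.

   Fallback: symmetry decides the site and the acetal is introduced last. It sets out from diol 2. Double carbamoylation (i-PrNCO, Et3N) should give 5-(benzyloxy)-1,3-phenylene bis(isopropylcarbamate) F8. After double N-silylation (TBSOTf, TMEDA), n-BuLi can be strongly directed only to the carbon between the two carbamates, and TMSCl should give 5-(benzyloxy)-2-(trimethylsilyl)-1,3-phenylene bis(isopropylcarbamate) F9. DBU/Et2NH removes both carbamates and one equivalent of PhNTf2 should give 5-(benzyloxy)-3-hydroxy-2-(trimethylsilyl)phenyl trifluoromethanesulfonate F10, since the first triflation deactivates the second phenoxide. MOMCl/i-Pr2NEt then gives aryl triflate 10.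

3. Step 11 (chemoselective bromination). Activation or ionisation of the electron-rich secondary benzylic hydroxyl could compete with substitution at the primary one.

   Fallback: the secondary hydroxyl is masked before the primary one exists. It sets out from aldol adduct 19. TESCl/imidazole should give (S)-4-benzyl-3-[(2S,3R)-2-(methoxymethoxy)-3-(triethylsilyloxy)-3-[3,4,5-tris(benzyloxy)phenyl]propanoyl]-1,3-oxazolidin-2-one F11. LiBH4 should give (2R,3R)-2-(methoxymethoxy)-3-(triethylsilyloxy)-3-[3,4,5-tris(benzyloxy)phenyl]propan-1-ol F12, and CBr4/PPh3 the bromide [(1R,2S)-3-bromo-2-(methoxymethoxy)-1-[3,4,5-tris(benzyloxy)phenyl]propoxy]triethylsilane F13. HF·pyridine (THF/pyridine, 0 °C) removes the triethylsilyl group and the route is rejoined at bromo alcohol 21.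

Further compounds
F1 | step 13 | (S)-4-benzyl-3-[(2S,3R)-3-(tert-butyldimethylsilyloxy)-2-(methoxymethoxy)-3-[3,4,5-tris(benzyloxy)phenyl]propanoyl]-1,3-oxazolidin-2-one | COCO[C@H](C(=O)N1C(=O)OC[C@@H]1Cc1ccccc1)[C@H](O[Si](C)(C)C(C)(C)C)c1cc(OCc2ccccc2)c(OCc2ccccc2)c(OCc2ccccc2)c1
F2 | step 13 | (2R,3R)-3-(tert-butyldimethylsilyloxy)-2-(methoxymethoxy)-3-[3,4,5-tris(benzyloxy)phenyl]propan-1-ol | OC[C@@H](OCOC)[C@H](O[Si](C)(C)C(C)(C)C)c1cc(OCc2ccccc2)c(OCc2ccccc2)c(OCc2ccccc2)c1
F3 | step 13 | (2R,3R)-3-(tert-butyldimethylsilyloxy)-2-(methoxymethoxy)-3-[3,4,5-tris(benzyloxy)phenyl]propyl trifluoromethanesulfonate | O=S(=O)(OC[C@@H](OCOC)[C@H](O[Si](C)(C)C(C)(C)C)c1cc(OCc2ccccc2)c(OCc2ccccc2)c(OCc2ccccc2)c1)C(F)(F)F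
F4 | step 13 | 1,3-difluoro-5-(methoxymethoxy)benzene | COCOc1cc(F)cc(F)c1
F5 | step 13 | 1-(benzyloxy)-3-fluoro-5-(methoxymethoxy)benzene | COCOc1cc(F)cc(OCc2ccccc2)c1
F6 | step 13 | tert-butyl{[(1R,2R)-3-[4-(benzyloxy)-2-fluoro-6-(methoxymethoxy)phenyl]-2-(methoxymethoxy)-1-[3,4,5-tris(benzyloxy)phenyl]propoxy}dimethylsilane | COCO[C@H](Cc1c(F)cc(OCc2ccccc2)cc1OCOC)[C@H](O[Si](C)(C)C(C)(C)C)c1cc(OCc2ccccc2)c(OCc2ccccc2)c(OCc2ccccc2)c1
F7 | step 13 | (1R,2R)-3-[4-(benzyloxy)-2-fluoro-6-(methoxymethoxy)phenyl]-2-(methoxymethoxy)-1-[3,4,5-tris(benzyloxy)phenyl]propan-1-ol | COCO[C@H](Cc1c(F)cc(OCc2ccccc2)cc1OCOC)[C@H](O)c1cc(OCc2ccccc2)c(OCc2ccccc2)c(OCc2ccccc2)c1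
F8 | step 4 | 5-(benzyloxy)-1,3-phenylene bis(isopropylcarbamate) | CC(C)NC(=O)Oc1cc(OCc2ccccc2)cc(OC(=O)NC(C)C)c1
F9 | step 4 | 5-(benzyloxy)-2-(trimethylsilyl)-1,3-phenylene bis(isopropylcarbamate) | CC(C)NC(=O)Oc1cc(OCc2ccccc2)cc(OC(=O)NC(C)C)c1[Si](C)(C)C
F10 | step 4 | 5-(benzyloxy)-3-hydroxy-2-(trimethylsilyl)phenyl trifluoromethanesulfonate | C[Si](C)(C)c1c(O)cc(OCc2ccccc2)cc1OS(=O)(=O)C(F)(F)F
F11 | step 11 | (S)-4-benzyl-3-[(2S,3R)-2-(methoxymethoxy)-3-(triethylsilyloxy)-3-[3,4,5-tris(benzyloxy)phenyl]propanoyl]-1,3-oxazolidin-2-one | COCO[C@H](C(=O)N1C(=O)OC[C@@H]1Cc1ccccc1)[C@H](O[Si](CC)(CC)CC)c1cc(OCc2ccccc2)c(OCc2ccccc2)c(OCc2ccccc2)c1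
F12 | step 11 | (2R,3R)-2-(methoxymethoxy)-3-(triethylsilyloxy)-3-[3,4,5-tris(benzyloxy)phenyl]propan-1-ol | OC[C@@H](OCOC)[C@H](O[Si](CC)(CC)CC)c1cc(OCc2ccccc2)c(OCc2ccccc2)c(OCc2ccccc2)c1
F13 | step 11 | [(1R,2S)-3-bromo-2-(methoxymethoxy)-1-[3,4,5-tris(benzyloxy)phenyl]propoxy]triethylsilane | BrC[C@@H](OCOC)[C@H](O[Si](CC)(CC)CC)c1cc(OCc2ccccc2)c(OCc2ccccc2)c(OCc2ccccc2)c1
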